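## Retrosynthetic overview

1. Target ⇒ break the ketone C(=O)–CH(Me) bond on the ring A (pentyl) side. An (R)-S-phenyl thioester becomes an acyl-nickel species (acyl anion equivalent) and couples with the racemic 2-(1-chloroethyl)pyranone of ring A. Two electrophilic carbons are joined by an enantioconvergent Ni/Mn reductive coupling, which sets the second R centre.
2. (R)-Thioester ⇒ S-phenyl chlorothioformate as carbonyl linchpin (a thiocarboxyl anion equivalent after nickel insertion and reduction) plus the racemic 2-(1-chloroethyl)pyranone of ring B (ethyl). The same chiral catalyst sets the first R centre.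
3. Both racemic chlorides ⇒ lateral dienolate chemistry on simple tetra-alkyl 4-pyranones: chlorination for ring B; butylation, chlorination, then methylation for ring A.
4. Ring order: ring B (step 1) and ring A (step 3) are both made at the start from pentan-3-one and a carboxylic acid in polyphosphoric acid. No ring is formed later.

Assumption: the (R,R) antipode of the Ph-BOX ligand, 2,2'-(propane-2,2-diyl)bis[(4R)-4-phenyl-4,5-dihydrooxazole], is taken to give the R centre with these pyranyl substrates; if the first coupling shows the opposite sense, the (S,S) ligand is used in both couplings.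

Abbreviation: dme = MeOCH2CH2OMe.

## Route

Step 1
Reactants: 1 pentan-3-one; 2 propanoic acid (2.2 equiv)
Product: 4 2,6-diethyl-3,5-dimethyl-4H-pyran-4-one, via triketone 3 (not isolated)
Conditions: polyphosphoric acid (medium), 100 °C, 6 h; ice water, extraction, distillation
Reagents that add atoms: propanoic acid, CCC(=O)O
Why: Acid-mediated double C-acylation of the ketone gives the 1,3,5-triketone, which cyclodehydrates in the same pot (polyphosphoric acid 4-pyranone synthesis); no stereocentre is formed.

Step 2
Reactants: 4 2,6-diethyl-3,5-dimethyl-4H-pyran-4-one; 5 hexachloroethane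
Product: 7 racemic 2-(1-chloroethyl)-6-ethyl-3,5-dimethyl-4H-pyran-4-one, via lithium dienolate 6 (not isolated)
Conditions: LiN(SiMe3)2 (1.05 equiv), THF, −78 °C, 30 min; cannulated into C2Cl6 (1.5 equiv), THF, −78 °C
Reagents that add atoms: hexachloroethane, ClC(Cl)(Cl)C(Cl)(Cl)Cl
Why: Vinylogous enolate formation at one of two equivalent lateral CH2 groups, then electrophilic enolate chlorination at the exocyclic carbon, turns the normally nucleophilic lateral carbon into an electrophile; the centre is left racemic because the later coupling is enantioconvergent.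

Step 3
Reactants: 1 pentan-3-one; 8 acetic acid (2.2 equiv)
Product: 10 2,3,5,6-tetramethyl-4H-pyran-4-one, via triketone 9 (not isolated)
Conditions: polyphosphoric acid (medium), 100 °C, 6 h; ice water, extraction, crystallisation
Reagents that add atoms: acetic acid, CC(=O)O
Why: Same polyphosphoric acid double acylation and cyclodehydration as step 1; no stereocentre.

Step 4
Reactants: 10 2,3,5,6-tetramethyl-4H-pyran-4-one; 11 1-iodobutane
Product: 13 2,3,5-trimethyl-6-pentyl-4H-pyran-4-one, via lithium dienolate 12 (not isolated)
Conditions: LiN(SiMe3)2 (1.05 equiv), THF, −78 °C, 30 min; n-BuI (1.2 equiv), DMPU, −78 → −20 °C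
Reagents that add atoms: 1-iodobutane, CCCCI
Why: Vinylogous enolate alkylation; only the 2- and 6-methyl groups are activated through the ring and they are equivalent, so mono-deprotonation and γ-alkylation give one product.

Step 5
Reactants: 13 2,3,5-trimethyl-6-pentyl-4H-pyran-4-one; 5 hexachloroethane
Product: 15 2-(chloromethyl)-3,5-dimethyl-6-pentyl-4H-pyran-4-one, via lithium dienolate 14 (not isolated)
Conditions: LiN(SiMe3)2 (1.05 equiv), THF, −78 °C, 20 min; cannulated into C2Cl6 (1.5 equiv), THF, −78 °C
Reagents that add atoms: hexachloroethane, ClC(Cl)(Cl)C(Cl)(Cl)Cl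
Why: Kinetic vinylogous deprotonation favours the methyl over the pentyl CH2 (less hindered, and its exocyclic enolate has no allylic 1,3-strain against the ring methyl); electrophilic enolate chlorination by inverse addition then avoids over-chlorination.

Step 6
Reactants: 15 2-(chloromethyl)-3,5-dimethyl-6-pentyl-4H-pyran-4-one; 16 iodomethane
Product: 18 racemic 2-(1-chloroethyl)-3,5-dimethyl-6-pentyl-4H-pyran-4-one, via chloro dienolate 17 (not isolated)
Conditions: 15 added slowly to LiN(SiMe3)2 (1.1 equiv), THF, −78 °C; MeI (3 equiv), −78 → −40 °C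
Reagents that add atoms: iodomethane, CI
Why: The CH2Cl protons are the most acidic lateral protons (chlorine plus vinylogous carbonyl), so a Darzens-type α-chloro dienolate forms selectively at −78 °C and is C-methylated (enolate alkylation), which fixes the chloride on the correct side chain; the centre is racemic by design.

Step 7
Reactants: 7 racemic 2-(1-chloroethyl)-6-ethyl-3,5-dimethyl-4H-pyran-4-one (1.0 equiv); 19 S-phenyl chlorothioformate (1.5 equiv)
Product: 20 S-phenyl (2R)-2-(6-ethyl-3,5-dimethyl-4-oxo-4H-pyran-2-yl)propanethioate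
Conditions: NiCl2·dme (10 mol %), (R,R)-Ph-BOX (22 mol %), Mn powder (3 equiv), 2,6-dimethylbenzoic acid (0.75 equiv), 3 Å MS, DMA/THF 3:7, 0 → 20 °C, 24 h
Reagents that add atoms: S-phenyl chlorothioformate, O=C(Cl)Sc1ccccc1
Why: Proposed new method: zerovalent nickel inserts into the C–Cl bond of the chlorothioformate much faster than into a C–S bond, Mn reduces the resulting acyl-nickel chloride so that it behaves as a thiocarboxyl anion equivalent, the planar pyranylethyl radical formed from either enantiomer of 7 is captured, and reductive elimination inside the chiral bis(oxazoline) pocket sets the R centre, with the hindered acid additive keeping the medium non-basic; closest known reactions are the nickel-catalysed enantioconvergent reductive coupling of acid chlorides with secondary benzylic chlorides and the nickel-catalysed reductive coupling of alkyl halides with chloroformates (cross-electrophile coupling).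

Step 8
Reactants: 20 S-phenyl (2R)-2-(6-ethyl-3,5-dimethyl-4-oxo-4H-pyran-2-yl)propanethioate (1.3 equiv); 18 racemic 2-(1-chloroethyl)-3,5-dimethyl-6-pentyl-4H-pyran-4-one (1.0 equiv)
Product: 21 (2R,4R)-2-(6-ethyl-3,5-dimethyl-4-oxo-4H-pyran-2-yl)-4-(3,5-dimethyl-4-oxo-6-pentyl-4H-pyran-2-yl)pentan-3-one (target)
Conditions: NiCl2·dme (15 mol %), (R,R)-Ph-BOX (33 mol %), Mn powder (3 equiv), 2,6-dimethylbenzoic acid (0.75 equiv), 3 Å MS, DMA/THF 3:7, 20 °C, 24 h; pH-neutral work-up, neutral silica, HPLC to remove any (2R,4S) isomer
Reagents that add atoms: none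
Why: Proposed new method: zerovalent nickel inserts into the acyl C–S bond of the aryl thioester, Mn reduction gives an acyl-nickel species acting as an acyl anion equivalent toward the second electrophile, and the radical from either enantiomer of 18 is captured and coupled under control of the same ligand to set the second R centre, while the existing centre of 20 is not enolised in the base-free, weakly acidic medium; closest known reactions are the nickel-catalysed reductive ketone synthesis from S-(2-pyridyl) thioesters and alkyl halides and the enantioconvergent acid chloride/benzylic chloride reductive coupling.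

## Compound list

1 | pentan-3-one | CCC(=O)CC | starting material
2 | propanoic acid | CCC(=O)O | starting material
3 | 4,6-dimethylnonane-3,5,7-trione (not isolated) | CCC(=O)C(C)C(=O)C(C)C(=O)CC | intermediate
4 | 2,6-diethyl-3,5-dimethyl-4H-pyran-4-one | CCc1oc(CC)c(C)c(=O)c1C | intermediate
5 | hexachloroethane | ClC(Cl)(Cl)C(Cl)(Cl)Cl | starting material
6 | lithium 6-ethyl-2-ethylidene-3,5-dimethyl-2H-pyran-4-olate (not isolated) | CC=C1OC(CC)=C(C)C(O[Li])=C1C | intermediate
7 | racemic 2-(1-chloroethyl)-6-ethyl-3,5-dimethyl-4H-pyran-4-one | CCc1oc(C(C)Cl)c(C)c(=O)c1C | intermediate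
8 | acetic acid | CC(=O)O | starting material
9 | 3,5-dimethylheptane-2,4,6-trione (not isolated) | CC(=O)C(C)C(=O)C(C)C(C)=O | intermediate
10 | 2,3,5,6-tetramethyl-4H-pyran-4-one | Cc1oc(C)c(C)c(=O)c1C | intermediate
11 | 1-iodobutane | CCCCI | starting material
12 | lithium 3,5,6-trimethyl-2-methylidene-2H-pyran-4-olate (not isolated) | C=C1OC(C)=C(C)C(O[Li])=C1C | intermediate
13 | 2,3,5-trimethyl-6-pentyl-4H-pyran-4-one | CCCCCc1oc(C)c(C)c(=O)c1C | intermediate
14 | lithium 3,5-dimethyl-2-methylidene-6-pentyl-2H-pyran-4-olate (not isolated) | C=C1OC(CCCCC)=C(C)C(O[Li])=C1C | intermediate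
15 | 2-(chloromethyl)-3,5-dimethyl-6-pentyl-4H-pyran-4-one | CCCCCc1oc(CCl)c(C)c(=O)c1C | intermediate
16 | iodomethane | CI | starting material
17 | lithium 2-(chloromethylidene)-3,5-dimethyl-6-pentyl-2H-pyran-4-olate (not isolated) | ClC=C1OC(CCCCC)=C(C)C(O[Li])=C1C | intermediate
18 | racemic 2-(1-chloroethyl)-3,5-dimethyl-6-pentyl-4H-pyran-4-one | CCCCCc1oc(C(C)Cl)c(C)c(=O)c1C | intermediate
19 | S-phenyl chlorothioformate (S-phenyl carbonochloridothioate) | O=C(Cl)Sc1ccccc1 | starting material
20 | S-phenyl (2R)-2-(6-ethyl-3,5-dimethyl-4-oxo-4H-pyran-2-yl)propanethioate | O=C(Sc1ccccc1)[C@H](C)c1oc(CC)c(C)c(=O)c1C | intermediate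
21 | (2R,4R)-2-(6-ethyl-3,5-dimethyl-4-oxo-4H-pyran-2-yl)-4-(3,5-dimethyl-4-oxo-6-pentyl-4H-pyran-2-yl)pentan-3-one | CCCCCc1oc([C@@H](C)C(=O)[C@H](C)c2oc(CC)c(C)c(=O)c2C)c(C)c(=O)c1C | target

## Step count and risks

Total steps: 8. Longest linear sequence: 5 (steps 3, 4, 5, 6, 8).

Most likely to fail, first: step 8. The thioester is α-branched and hindered, C–S insertion may be slow, and both centres of 21 are acidic (each is flanked by the ketone and a pyranone), so yield and diastereomeric purity are at risk. Fallback, setting out from 20 and returning at 21: form the ketone last, by oxidation. Fukuyama reduction of 20 (Et3SiH, Pd on carbon, acetone, 20 °C) gives (2R)-2-(6-ethyl-3,5-dimethyl-4-oxo-4H-pyran-2-yl)propanal F2. Chloride 18 is converted in the flask (Zn dust, LiCl, THF, 0 °C) into [1-(3,5-dimethyl-4-oxo-6-pentyl-4H-pyran-2-yl)ethyl]zinc chloride F3, which adds Barbier-fashion to F2. This gives the secondary alcohol 2-[(2S,4S)-4-(6-ethyl-3,5-dimethyl-4-oxo-4H-pyran-2-yl)-3-hydroxypentan-2-yl]-3,5-dimethyl-6-pentyl-4H-pyran-4-one F4, as either carbinol epimer. It has the same spatial arrangement at both methyl-bearing centres as 21; the descriptors change only because the carbinol carbon ranks below the pyranyl carbon. The new methyl-bearing centre is not controlled in this addition, so the wanted diastereomers are separated by chromatography at the alcohol stage, where the centres are configurationally stable. Dess–Martin periodinane (NaHCO3, CH2Cl2, 0 °C) then gives 21.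

Second: step 7. The asymmetric coupling with a chlorothioformate is without direct precedent; loss of CO from the thiocarboxyl-nickel species, giving a nickel thiolate and then sulfide, and over-reaction of the product thioester are the main threats. Fallback, setting out from 4 and returning at 20: normal-polarity acylation plus resolution. Dienolate 6 (from 4 with 2.1 equiv LiN(SiMe3)2, THF, −78 °C) is acylated with 19 to give racemic S-phenyl 2-(6-ethyl-3,5-dimethyl-4-oxo-4H-pyran-2-yl)propanethioate F1. The enantiomers are separated by preparative chromatography on a chiral stationary phase; the R enantiomer is 20, and the S enantiomer is racemised with catalytic Et3N and recycled.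

Third: step 6. The α-chloro dienolate 17 may self-alkylate on unreacted 15 or decompose as a carbenoid before it is methylated. Fallback, setting out from 15 and returning at 18: build the secondary centre by carbonyl addition. Kornblum oxidation of 15 (DMSO, NaHCO3, NaI cat., 80 °C) gives 3,5-dimethyl-4-oxo-6-pentyl-4H-pyran-2-carbaldehyde F5. MeMgBr (THF, −78 °C) gives racemic 2-(1-hydroxyethyl)-3,5-dimethyl-6-pentyl-4H-pyran-4-one F6, and SOCl2 (CH2Cl2, 0 °C) gives 18.

## Further compounds

F1 | step 7 | racemic S-phenyl 2-(6-ethyl-3,5-dimethyl-4-oxo-4H-pyran-2-yl)propanethioate | O=C(Sc1ccccc1)C(C)c1oc(CC)c(C)c(=O)c1C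
F2 | step 8 | (2R)-2-(6-ethyl-3,5-dimethyl-4-oxo-4H-pyran-2-yl)propanal | O=C[C@H](C)c1oc(CC)c(C)c(=O)c1C
F3 | step 8 | [1-(3,5-dimethyl-4-oxo-6-pentyl-4H-pyran-2-yl)ethyl]zinc chloride | CCCCCc1oc(C(C)[Zn]Cl)c(C)c(=O)c1C
F4 | step 8 | 2-[(2S,4S)-4-(6-ethyl-3,5-dimethyl-4-oxo-4H-pyran-2-yl)-3-hydroxypentan-2-yl]-3,5-dimethyl-6-pentyl-4H-pyran-4-one (either carbinol epimer) | CCCCCc1oc([C@@H](C)C(O)[C@H](C)c2oc(CC)c(C)c(=O)c2C)c(C)c(=O)c1C
F5 | step 6 | 3,5-dimethyl-4-oxo-6-pentyl-4H-pyran-2-carbaldehyde | CCCCCc1oc(C=O)c(C)c(=O)c1C
F6 | step 6 | racemic 2-(1-hydroxyethyl)-3,5-dimethyl-6-pentyl-4H-pyran-4-one | CCCCCc1oc(C(C)O)c(C)c(=O)c1C
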